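**Plan**

1. Drimane numbering is used: ring A = C1–C5 and C10, ring B = C5–C10, C11 = the CCl(aryl) carbon, C12 = the methyl group on C8. The enabling feature is in ring B: the CHMe carbon C8 is bonded to the alkene carbon C9, whose partner C11 carries Cl and the arene. This is the pattern left when a methyl ketone (C8, C12) adds to one carbon of a titanium-bound aryl alkyne (C9≡C11) and the second C–Ti bond is chlorinated.
2. Retrosynthetic cuts, in order: quinone to silyl-protected phenol; C8–H to C8–OH; C8–C9 together with C11–Cl (ring B opens to an alkynyl methyl ketone); C9–C10 (to a ring-A alkene and an arylethynyl sulfone).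
3. With ring B open, C1–C8, C10, C12 and the three other methyl groups are the thirteen carbons of α-ionone; C9, C11 and the arene come from o-vanillin.
4. Forward: ring A is bought as (S)-α-ionone; the aryl alkyne is attached at C10 by iron-hydride hydrogen-atom transfer; ring B is closed by divalent titanium and chlorinated; dehydration, diimide reduction, desilylation and phenol oxidation finish the route.
5. Stereochemistry: C5 comes from (S)-α-ionone; C10 from radical capture anti to the C5 side chain; the alkene geometry from syn addition across the alkyne and retentive chlorination; C8 from diimide attack on the face opposite the C10 methyl group.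

Key step: step 9

Assumption: enantiopure (S)-α-ionone is taken as purchasable (it is also reachable from cheap racemic α-ionone by the established lipase resolution at the α-ionol stage).
Assumption: the key-step alcohol is drawn as the 8α-hydroxy (8R) epimer expected from a chair ring B; the 8β epimer would serve equally, because C8 becomes planar one step later.
Ar = 3-methoxy-2-(triisopropylsilyloxy)phenyl; α/β = below/above the decalin plane with the C10 methyl group β.

**Route**

Step 1
Reactants: 1 o-vanillin (2-hydroxy-3-methoxybenzaldehyde)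
Product: 2 3-methoxy-2-(triisopropylsilyloxy)benzaldehyde
Conditions: i-Pr3SiCl, imidazole, DMF, rt
Reagents that add atoms: triisopropylsilyl chloride, CC(C)[Si](Cl)(C(C)C)C(C)C
Why: Imidazole-promoted O-silylation of the phenol; the hindered silyl ether is chosen because it must outlast butyllithium, peracid, hot ethanol, dilute acid and the Grignard/titanium reagent before fluoride removes it.

Step 2
Reactants: 2 3-methoxy-2-(triisopropylsilyloxy)benzaldehyde
Product: 3 [2-(2,2-dibromoethenyl)-6-methoxyphenoxy]triisopropylsilane
Conditions: CBr4, PPh3, Zn dust, CH2Cl2, 0 °C → rt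
Reagents that add atoms: carbon tetrabromide, BrC(Br)(Br)Br
Why: First stage of the Corey–Fuchs sequence, a Wittig-type dibromo-olefination of the aldehyde by the ylide made from CBr4, PPh3 and Zn under neutral conditions that leave the aryl silyl ether alone.

Step 3
Reactants: 3 [2-(2,2-dibromoethenyl)-6-methoxyphenoxy]triisopropylsilane
Product: 5 [2-methoxy-6-(phenylsulfanylethynyl)phenoxy]triisopropylsilane, via lithium acetylide 4 (not isolated)
Conditions: n-BuLi (2.1 equiv), THF, −78 °C; PhSSPh, −78 °C → rt
Reagents that add atoms: diphenyl disulfide, c1ccc(SSc2ccccc2)cc1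
Why: Second stage of the Corey–Fuchs sequence (bromine–lithium exchange, Fritsch–Buttenberg–Wiechell rearrangement, deprotonation to acetylide 4) followed by sulfenylation of the acetylide with the disulfide.

Step 4
Reactants: 5 [2-methoxy-6-(phenylsulfanylethynyl)phenoxy]triisopropylsilane
Product: 7 [2-methoxy-6-(phenylsulfonylethynyl)phenoxy]triisopropylsilane (Ar–C≡C–SO2Ph), via alkynyl sulfoxide 6 (not isolated)
Conditions: mCPBA (2.2 equiv), CH2Cl2, 0 °C → rt
Reagents that add atoms: 3-chloroperoxybenzoic acid, OOC(=O)c1cccc(Cl)c1
Why: Peracid oxidation at sulfur (sulfide to sulfoxide to sulfone) is far faster than attack on the alkyne or the arene and is the standard preparation of acetylenic sulfones.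

Step 5
Reactants: 8 (S)-α-ionone, (3E)-4-[(1S)-2,6,6-trimethylcyclohex-2-en-1-yl]but-3-en-2-one
Product: 9 (S)-dihydro-α-ionone, 4-[(1S)-2,6,6-trimethylcyclohex-2-en-1-yl]butan-2-one
Conditions: H2 (1 atm), RhCl(PPh3)3 (5 mol %), benzene, rt
Reagents that add atoms: none
Why: Homogeneous hydrogenation with RhCl(PPh3)3 should reduce the disubstituted enone alkene and leave the trisubstituted ring alkene, the ketone and (under neutral conditions) the base-sensitive C5 stereocentre untouched.

Step 6
Reactants: 9 (S)-dihydro-α-ionone
Product: 10 2-methyl-2-{2-[(1S)-2,6,6-trimethylcyclohex-2-en-1-yl]ethyl}-1,3-dioxolane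
Conditions: HOCH2CH2OH, PPTS (cat.), benzene, reflux, Dean–Stark
Reagents that add atoms: ethylene glycol, OCCO
Why: Acid-catalysed ketalisation with azeotropic removal of water; the dioxolane keeps the C10 radical of the next step from adding to the C8 carbonyl group (a known cyclisation under the same iron hydride conditions) and keeps the silane from reducing the ketone.

Step 7
Reactants: 10 dioxolane of (S)-dihydro-α-ionone; 7 arylethynyl phenyl sulfone
Product: 11 2-{2-[(1S,2S)-2-(Ar-ethynyl)-2,6,6-trimethylcyclohexyl]ethyl}-2-methyl-1,3-dioxolane (alkyne trans to the side chain; 5S,10S in drimane numbering)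
Conditions: Fe(acac)3 (30 mol %), PhSiH3, EtOH/HOCH2CH2OH 5:1, 60 °C
Reagents that add atoms: none
Why: Mukaiyama-type hydrogen-atom transfer from an iron hydride puts H on C1 and leaves the tertiary C10 radical (Markovnikov), which adds to the sulfonyl-bearing carbon of 7 and expels PhSO2• (radical alkynylation with an acetylenic sulfone, a known hydroalkynylation of unactivated alkenes); the alkyne should enter anti to the C5 side chain because the other face is covered by that chain and by the axial C4 methyl group 1,3 to C10, which sets C10 and the later trans ring fusion.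

Step 8
Reactants: 11 alkynyl dioxolane
Product: 12 4-[(1S,2S)-2-(Ar-ethynyl)-2,6,6-trimethylcyclohexyl]butan-2-one (alkynyl methyl ketone; alkyne trans to the side chain)
Conditions: 1 M HCl, THF, rt
Reagents that add atoms: water, O
Why: Mild aqueous acid hydrolysis of the dioxolane, to which the aryl triisopropylsilyl ether and the internal alkyne are stable.

Step 9
Reactants: 12 alkynyl methyl ketone
Product: 16 (2R,4aS,8aS)-1-[(Z)-chloro(Ar)methylidene]-2,5,5,8a-tetramethyldecahydronaphthalen-2-ol (trans-decalin; 8α-OH and 8β-CH3; Cl cis to C8 and Ar cis to C10; Z only because C8 bears oxygen), via titanacyclopropene 13 (not isolated), via oxatitanacyclopentene 14 (not isolated), via titanium alkoxide 15 (not isolated)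
Conditions: Ti(OiPr)4 (1.5 equiv), i-PrMgCl (3.0 equiv, slow addition), Et2O, −78 → −40 °C; NCS, THF, −40 → 0 °C; aq NaHCO3
Reagents that add atoms: N-chlorosuccinimide, O=C1CCC(=O)N1Cl
Why: Ti(OiPr)4 and two equivalents of i-PrMgCl give (η2-propene)Ti(OiPr)2, a source of divalent titanium that trades propene for the aryl alkyne (titanacyclopropene 13); the tethered C8 ketone inserts into the Ti–C9 bond to give oxatitanacyclopentene 14, N-chlorosuccinimide replaces titanium on C11 by chlorine with retention (15), and hydrolysis frees the alcohol. The closest known reaction type is the titanium-alkoxide-mediated (Kulinkovich-type reagent) intramolecular reductive coupling of an alkyne with a carbonyl group followed by halogen cleavage of the alkenyl–titanium bond, here with N-chlorosuccinimide as the halogen source; two electrophilic carbons are joined because the low-valent metal makes the alkyne the nucleophile. Ring B closes in the 6-exo-dig sense through the new C8–C9 bond, the four-atom tether C10–C5–C6–C7 leaving no other size, since bonding of C8 to C11 would need a seven-membered ring with its alkene held inside the metallacycle. The only new stereocentre, the C8 carbinol, is controlled by the planar oxatitanacycle, which holds O in the plane of the C9=C11 bond (equatorial, α) and leaves the methyl group axial on a chair ring B; its configuration does not matter because C8 is planarised in step 10. The selectivity that counts is the alkene geometry: C8 and titanium add syn across the alkyne and chlorination is retentive, so Cl ends cis to C8 and the arene cis to C10, the more crowded isomer, fixed here by the metallacycle and not by thermodynamics. Chemoselectivity rests on slow addition of the Grignard reagent to 12 premixed with excess Ti(OiPr)4 at −78 °C, so that transmetalation to titanium outruns addition to the methyl ketone, and on the C–Ti bond being far more nucleophilic toward N-chlorosuccinimide than the arene.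

Step 10
Reactants: 16 chloro alcohol
Product: 18 (4aS,8aS)-1-[(E)-chloro(Ar)methylidene]-5,5,8a-trimethyl-2-methylidenedecahydronaphthalene (exocyclic C8=C12 alkene; Cl cis to C8), via C8 sulfamate 17 (not isolated)
Conditions: Burgess reagent (MeO2CN−SO2N+Et3), benzene, rt → 50 °C
Reagents that add atoms: none
Why: Burgess dehydration by syn elimination of sulfamate 17; loss of a C12 hydrogen should win because the equatorial C8–O bond has no syn-periplanar ring hydrogen and because a C7=C8 alkene would press the C12 methyl into the plane of the chloroalkene against chlorine (allylic 1,3-strain), while the non-acidic conditions avoid ionisation to the allyl cation.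

Step 11
Reactants: 18 exocyclic diene
Product: 19 (2S,4aS,8aS)-1-[(E)-chloro(Ar)methylidene]-2,5,5,8a-tetramethyldecahydronaphthalene (8β-CH3 axial and cis to the C10 methyl; Cl cis to C8)
Conditions: 2-O2NC6H4SO2NHNH2, Et3N, CH2Cl2, rt
Reagents that add atoms: none
Why: Diimide transfers H2 in a concerted syn fashion to the 1,1-disubstituted alkene only, sparing the tetrasubstituted chloroalkene and the C–Cl bond that hydrogenation over palladium would endanger; attack from the α face, opposite the axial C10 methyl group, puts H on that face of C8 and sets the axial 8β-methyl group (8S).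

Step 12
Reactants: 19 silyl ether
Product: 20 2-{(E)-chloro[(2S,4aS,8aS)-2,5,5,8a-tetramethyloctahydronaphthalen-1(2H)-ylidene]methyl}-6-methoxyphenol
Conditions: Bu4NF, AcOH, THF, 0 °C
Reagents that add atoms: none
Why: Fluoride cleaves the aryl O–Si bond; acetic acid buffers the phenoxide so that the electron-rich phenol is not air-oxidised, and the vinyl chloride is inert.

Step 13
Reactants: 20 phenol
Product: 21 2-{(E)-chloro[(2S,4aS,8aS)-2,5,5,8a-tetramethyloctahydronaphthalen-1(2H)-ylidene]methyl}-6-methoxycyclohexa-2,5-diene-1,4-dione (CNP0249629.1)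
Conditions: (KSO3)2NO (2.5 equiv), KH2PO4, acetone/H2O, rt
Reagents that add atoms: potassium nitrosodisulfonate, [K+].[K+].[O]N(S(=O)(=O)[O-])S(=O)(=O)[O-]
Why: Teuber oxidation, in which two equivalents of the nitroxyl radical oxidise the phenol, whose para position is free, to the para-quinone (the new carbonyl oxygen comes from the reagent) under buffered aqueous conditions that touch neither the chloroalkene nor the stereocentres.

**Compound list**

1 | o-vanillin (2-hydroxy-3-methoxybenzaldehyde) | COc1cccc(C=O)c1O | starting material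
2 | 3-methoxy-2-(triisopropylsilyloxy)benzaldehyde | COc1cccc(C=O)c1O[Si](C(C)C)(C(C)C)C(C)C | intermediate
3 | [2-(2,2-dibromoethenyl)-6-methoxyphenoxy]triisopropylsilane | COc1cccc(C=C(Br)Br)c1O[Si](C(C)C)(C(C)C)C(C)C | intermediate
4 | lithium acetylide of (2-ethynyl-6-methoxyphenoxy)triisopropylsilane (not isolated) | COc1cccc(C#C[Li])c1O[Si](C(C)C)(C(C)C)C(C)C | intermediate
5 | [2-methoxy-6-(phenylsulfanylethynyl)phenoxy]triisopropylsilane | COc1cccc(C#CSc2ccccc2)c1O[Si](C(C)C)(C(C)C)C(C)C | intermediate
6 | [2-methoxy-6-(phenylsulfinylethynyl)phenoxy]triisopropylsilane (racemic at sulfur; not isolated) | COc1cccc(C#CS(=O)c2ccccc2)c1O[Si](C(C)C)(C(C)C)C(C)C | intermediate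
7 | [2-methoxy-6-(phenylsulfonylethynyl)phenoxy]triisopropylsilane | COc1cccc(C#CS(=O)(=O)c2ccccc2)c1O[Si](C(C)C)(C(C)C)C(C)C | intermediate
8 | (S)-α-ionone | CC(=O)/C=C/[C@H]1C(C)(C)CCC=C1C | starting material
9 | (S)-dihydro-α-ionone | CC(=O)CC[C@H]1C(C)(C)CCC=C1C | intermediate
10 | 2-methyl-2-{2-[(1S)-2,6,6-trimethylcyclohex-2-en-1-yl]ethyl}-1,3-dioxolane | CC1(CC[C@H]2C(C)(C)CCC=C2C)OCCO1 | intermediate
11 | 2-{2-[(1S,2S)-2-(Ar-ethynyl)-2,6,6-trimethylcyclohexyl]ethyl}-2-methyl-1,3-dioxolane | CC1(CC[C@H]2C(C)(C)CCC[C@]2(C)C#Cc3cccc(OC)c3O[Si](C(C)C)(C(C)C)C(C)C)OCCO1 | intermediate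
12 | 4-[(1S,2S)-2-(Ar-ethynyl)-2,6,6-trimethylcyclohexyl]butan-2-one | CC(=O)CC[C@H]1C(C)(C)CCC[C@]1(C)C#Cc1cccc(OC)c1O[Si](C(C)C)(C(C)C)C(C)C | intermediate
13 | titanacyclopropene of 12, Ti(OiPr)2 bridging C9 and C11 (not isolated) | CC(=O)CC[C@H]1C(C)(C)CCC[C@]1(C)C2=C(c3cccc(OC)c3O[Si](C(C)C)(C(C)C)C(C)C)[Ti]2(OC(C)C)OC(C)C | intermediate
14 | oxatitanacyclopentene, ring Ti–O–C8–C9=C11 fused to the new ring B (not isolated) | COc1cccc(C2=C3[C@](C)(O[Ti]2(OC(C)C)OC(C)C)CC[C@H]4C(C)(C)CCC[C@]34C)c1O[Si](C(C)C)(C(C)C)C(C)C | intermediate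
15 | titanium alkoxide of 16, C8–O–Ti(OiPr)2(succinimidyl) (not isolated) | COc1cccc(/C(Cl)=C2/[C@](C)(O[Ti](OC(C)C)(OC(C)C)N3C(=O)CCC3=O)CC[C@H]4C(C)(C)CCC[C@]24C)c1O[Si](C(C)C)(C(C)C)C(C)C | intermediate
16 | (2R,4aS,8aS)-1-[(Z)-chloro(Ar)methylidene]-2,5,5,8a-tetramethyldecahydronaphthalen-2-ol | COc1cccc(/C(Cl)=C2/[C@](C)(O)CC[C@H]3C(C)(C)CCC[C@]23C)c1O[Si](C(C)C)(C(C)C)C(C)C | intermediate
17 | triethylammonium salt of the C8 N-(methoxycarbonyl)sulfamate ester of 16 (not isolated) | COc1cccc(/C(Cl)=C2/[C@](C)(OS(=O)(=O)[N-]C(=O)OC)CC[C@H]3C(C)(C)CCC[C@]23C)c1O[Si](C(C)C)(C(C)C)C(C)C.CC[NH+](CC)CC | intermediate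
18 | (4aS,8aS)-1-[(E)-chloro(Ar)methylidene]-5,5,8a-trimethyl-2-methylidenedecahydronaphthalene | COc1cccc(/C(Cl)=C2/C(=C)CC[C@H]3C(C)(C)CCC[C@]23C)c1O[Si](C(C)C)(C(C)C)C(C)C | intermediate
19 | (2S,4aS,8aS)-1-[(E)-chloro(Ar)methylidene]-2,5,5,8a-tetramethyldecahydronaphthalene | COc1cccc(/C(Cl)=C2/[C@@H](C)CC[C@H]3C(C)(C)CCC[C@]23C)c1O[Si](C(C)C)(C(C)C)C(C)C | intermediate
20 | 2-{(E)-chloro[(2S,4aS,8aS)-2,5,5,8a-tetramethyloctahydronaphthalen-1(2H)-ylidene]methyl}-6-methoxyphenol | COc1cccc(/C(Cl)=C2/[C@@H](C)CC[C@H]3C(C)(C)CCC[C@]23C)c1O | intermediate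
21 | 2-{(E)-chloro[(2S,4aS,8aS)-2,5,5,8a-tetramethyloctahydronaphthalen-1(2H)-ylidene]methyl}-6-methoxycyclohexa-2,5-diene-1,4-dione (CNP0249629.1) | COC1=CC(=O)C=C(/C(Cl)=C2/[C@@H](C)CC[C@H]3C(C)(C)CCC[C@]23C)C1=O | target

**Step count and risks**

Total step count: 13. Longest linear sequence: 11 steps (o-vanillin through steps 1–4 and 7–13); the ionone branch is 9 steps (steps 5–13).

The three steps most likely to fail, riskiest first:

Step 9. What may go wrong: the hindered, aryl-flanked C11–Ti bond is protonated on work-up instead of being chlorinated, or N-chlorosuccinimide is consumed by the excess low-valent titanium, so that the halogen is lost. The fallback sets out from 12 and keeps the titanium closure. Oxatitanacycle 14 is instead cleaved with I2, the standard electrophile for alkenyl–titanium bonds, to give the vinyl iodide (2R,4aS,8aS)-1-[(Z)-iodo(Ar)methylidene]-2,5,5,8a-tetramethyldecahydronaphthalen-2-ol F1. The iodide is then exchanged in a separate operation: MeLi (1 equiv, to form the C8 alkoxide), t-BuLi (2 equiv), Et2O, −78 °C, then C2Cl6. The alkenyllithium should be held on the C8 side by chelation to the neighbouring lithium alkoxide, so chlorine arrives cis to C8. The route is rejoined at 16.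

Step 7. What may go wrong: capture of the C10 radical on the wrong face (alkyne cis to the side chain), or reduction of the radical to the saturated ring before it meets the sulfone. The fallback sets out from 10 and replaces radical capture by a polar conjugate addition under stereoelectronic control.
- Allylic oxidation at C2 (CrO3, 3,5-dimethylpyrazole, CH2Cl2, −20 °C) gives the enone (S)-4-[2-(2-methyl-1,3-dioxolan-2-yl)ethyl]-3,5,5-trimethylcyclohex-2-en-1-one F2.
- The terminal alkyne (2-ethynyl-6-methoxyphenoxy)triisopropylsilane F3 is made from dibromide 3 (n-BuLi, 2 equiv, THF, −78 °C, then water).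
- F3 is converted to its dimethylaluminium acetylide (n-BuLi, then Me2AlCl) and added to F2 with zerovalent nickel made in the flask from Ni(acac)2 and i-Bu2AlH (cat.), Et2O, −5 °C. Axial attack anti to the C5 substituent should give the β-alkynyl ketone with the C10 quaternary centre, the C2 ketone of 11, F4. This addition onto a hindered, isophorone-like β,β-disubstituted enone is itself demanding.
- The C2 carbonyl is removed through the tosylhydrazone F5 (TsNHNH2, EtOH), reduced with catecholborane and then NaOAc·3H2O.

The route is rejoined at 11.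

Step 10. What may go wrong: elimination into the ring (C7=C8) instead of toward C12, giving a trisubstituted alkene that diimide reduces too slowly. The fallback sets out from 16. The same dehydration is run, and the endocyclic diene (4aS,8aS)-1-[(E)-chloro(Ar)methylidene]-2,5,5,8a-tetramethyl-1,4,4a,5,6,7,8,8a-octahydronaphthalene F6, alone or mixed with 18, is not separated. It is hydrogenated with H2 and [Ir(cod)(PCy3)(py)]PF6 in CH2Cl2, a cationic catalyst that reduces hindered trisubstituted and 1,1-disubstituted alkenes. Hydrogen should arrive from the face opposite the C10 methyl group, and the tetrasubstituted, chlorine- and aryl-bearing C9=C11 bond next to the quaternary C10 should be too crowded to bind. Both dienes converge on 19, where the route is rejoined.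

Further compounds

F1 | step 9 | (2R,4aS,8aS)-1-[(Z)-iodo(Ar)methylidene]-2,5,5,8a-tetramethyldecahydronaphthalen-2-ol | COc1cccc(/C(I)=C2/[C@](C)(O)CC[C@H]3C(C)(C)CCC[C@]23C)c1O[Si](C(C)C)(C(C)C)C(C)C
F2 | step 7 | (S)-4-[2-(2-methyl-1,3-dioxolan-2-yl)ethyl]-3,5,5-trimethylcyclohex-2-en-1-one | CC1(CC[C@H]2C(C)(C)CC(=O)C=C2C)OCCO1
F3 | step 7 | (2-ethynyl-6-methoxyphenoxy)triisopropylsilane | COc1cccc(C#C)c1O[Si](C(C)C)(C(C)C)C(C)C
F4 | step 7 | (3S,4S)-3-(Ar-ethynyl)-3,5,5-trimethyl-4-[2-(2-methyl-1,3-dioxolan-2-yl)ethyl]cyclohexan-1-one | CC1(CC[C@H]2C(C)(C)CC(=O)C[C@]2(C)C#Cc3cccc(OC)c3O[Si](C(C)C)(C(C)C)C(C)C)OCCO1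
F5 | step 7 | 4-methylbenzenesulfonylhydrazone of F4 | CC1(CC[C@H]2C(C)(C)CC(=NNS(=O)(=O)c3ccc(C)cc3)C[C@]2(C)C#Cc4cccc(OC)c4O[Si](C(C)C)(C(C)C)C(C)C)OCCO1
F6 | step 10 | (4aS,8aS)-1-[(E)-chloro(Ar)methylidene]-2,5,5,8a-tetramethyl-1,4,4a,5,6,7,8,8a-octahydronaphthalene (C7=C8 diene) | COc1cccc(/C(Cl)=C2/C(C)=CC[C@H]3C(C)(C)CCC[C@]23C)c1O[Si](C(C)C)(C(C)C)C(C)C
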